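Everything rests on C9 (eremophilane numbering; ring A = C1–C5 and C10, ring B = C5–C10). It is the only carbon that carries a bond to the ring-fusion carbon C10, a bond to the carbonyl carbon C8 and a C–O bond. C9 is introduced as the carbenoid carbon of a diazoketone tethered to quaternary C5 of a finished ring A cyclohexene (C3 silyl ether, cis C4/C5 methyls, C7 isopropenyl centre preset). One rhodium-catalysed addition across C1=C10 forges C9–C10 and C1–C9. This closes ring B and a cyclopropane and fixes the cis ring fusion. Electron transfer then cuts the extra C1–C9 bond and releases only the C8–C9 enolate for hydroxylation. Desilylation and double angeloylation follow.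

Key step: step 15

Conventions: eremophilane numbering is used for all intermediates (the ring carbons of 1 become C1–C5 and C10). β is the face of the C5 methyl group and α is the opposite face.

Assumption: in step 2 the lipase is taken to hydrolyse the (R)-acetate of 2 faster than the (S)-acetate, the sense expected when the acyl side of the ring acts as the large substituent.

Step 1
Reactants: 1 3-ethoxy-2-methylcyclohex-2-en-1-one
Product: 2 rac-6-acetoxy-3-ethoxy-2-methylcyclohex-2-en-1-one
Conditions: Mn(OAc)3, benzene, reflux (Dean–Stark)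
Reagents that add atoms: manganese(III) acetate, CC(=O)[O-].CC(=O)[O-].CC(=O)[O-].[Mn+3]
Why: Mn(III)-mediated α'-acetoxylation of an enone: the cross-conjugated enolate forms at the ring CH2 next to the carbonyl (future C3), which places the oxygen that ends as the C3 ester oxygen.

Step 2
Reactants: 2 rac-6-acetoxy-3-ethoxy-2-methylcyclohex-2-en-1-one
Product: 3 (R)-3-ethoxy-6-hydroxy-2-methylcyclohex-2-en-1-one
Conditions: Amano lipase PS, pH 7 phosphate buffer/MTBE, rt, stopped near half conversion
Reagents that add atoms: none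
Why: Lipase-catalysed enantioselective ester hydrolysis (kinetic resolution) frees the (R)-alcohol and thereby sets C3, while the (S)-acetate stays esterified and is removed by chromatography.

Step 3
Reactants: 3 (R)-3-ethoxy-6-hydroxy-2-methylcyclohex-2-en-1-one
Product: 4 (R)-6-(tert-butyldimethylsilyloxy)-3-ethoxy-2-methylcyclohex-2-en-1-one
Conditions: TBSCl, imidazole, DMF, rt
Reagents that add atoms: tert-butyldimethylsilyl chloride, CC(C)(C)[Si](C)(C)Cl
Why: Standard imidazole-promoted silylation of a secondary alcohol gives an ether that survives cuprates, strong bases, Pd, boranes, Rh carbenoids and Li/NH3.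

Step 4
Reactants: 4 (R)-6-(tert-butyldimethylsilyloxy)-3-ethoxy-2-methylcyclohex-2-en-1-one
Product: 6 (R)-4-(tert-butyldimethylsilyloxy)-2-methylcyclohex-2-en-1-one, via allylic alcohol 5 (not isolated)
Conditions: DIBAL-H, CH2Cl2, −78 °C; then 1 M HCl, THF, 0 °C
Reagents that add atoms: water, O
Why: Stork–Danheiser reduction–hydrolysis of a vinylogous ester: 1,2-hydride addition followed by acid-induced loss of water and ethanol transposes the carbonyl (now C10), leaves the enone C5(Me)=C4 and does not touch the C3 centre, which has become the γ-carbon.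

Step 5
Reactants: 6 (R)-4-(tert-butyldimethylsilyloxy)-2-methylcyclohex-2-en-1-one; 7 allyl bromide
Product: 9 (2R,3R,4R)-2-allyl-4-(tert-butyldimethylsilyloxy)-2,3-dimethylcyclohexan-1-one, via lithium enolate 8 (not isolated)
Conditions: Me2CuLi (MeLi, CuI), Et2O, −78 → 0 °C; then allyl bromide, DMPU, THF, −30 °C → rt
Reagents that add atoms: lithium dimethylcuprate, [Li+].C[Cu-]C; allyl bromide 7, C=CCBr
Why: Anti-selective conjugate addition–enolate alkylation (three-component coupling): the cuprate adds to C4 trans to the neighbouring pseudoaxial C3 silyloxy group, and the regiodefined C5–C10 enolate 8, whose new C4 methyl sits pseudoaxial to avoid A(1,2) strain, is allylated on the opposite α face, so the C4/C5 methyls end cis and the C5–C6 bond is made without a neopentyl electrophile or a C6 radical.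

Step 6
Reactants: 9 (2R,3R,4R)-2-allyl-4-(tert-butyldimethylsilyloxy)-2,3-dimethylcyclohexan-1-one
Product: 10 (4R,5R,6R)-6-allyl-4-(tert-butyldimethylsilyloxy)-5,6-dimethylcyclohex-1-en-1-yl triflate
Conditions: KHMDS, THF, −78 °C; PhNTf2, −78 → 0 °C
Reagents that add atoms: N-phenylbis(trifluoromethanesulfonimide), O=S(=O)(N(c1ccccc1)S(=O)(=O)C(F)(F)F)C(F)(F)F
Why: Enolate O-triflation: C5 is quaternary, so the C10 ketone can enolise only toward C1 and the position of the future C1=C10 alkene is unambiguous.

Step 7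
Reactants: 10 (4R,5R,6R)-6-allyl-4-(tert-butyldimethylsilyloxy)-5,6-dimethylcyclohex-1-en-1-yl triflate
Product: 11 tert-butyl{[(1R,2R,3S)-3-allyl-2,3-dimethylcyclohex-4-en-1-yl]oxy}dimethylsilane
Conditions: Pd(OAc)2 (cat.), PPh3, HCO2H, n-Bu3N, DMF, 60 °C
Reagents that add atoms: none
Why: Palladium-catalysed formate reduction of a vinyl triflate (oxidative addition, decarboxylative hydride transfer, reductive elimination) replaces OTf by H without moving the double bond, as established for triflates next to quaternary carbons.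

Step 8
Reactants: 11 tert-butyl{[(1R,2R,3S)-3-allyl-2,3-dimethylcyclohex-4-en-1-yl]oxy}dimethylsilane
Product: 13 3-[(1S,5R,6R)-5-(tert-butyldimethylsilyloxy)-1,6-dimethylcyclohex-2-en-1-yl]propan-1-ol, via B-alkyl-9-BBN adduct 12 (not isolated)
Conditions: 9-BBN-H, THF, 0 °C → rt; then NaOH, H2O2, 0 °C
Reagents that add atoms: 9-BBN-H, B1C2CCCC1CCC2 (atoms in 12 only); hydrogen peroxide, OO
Why: Anti-Markovnikov hydroboration–oxidation: 9-BBN reacts with the monosubstituted allyl alkene far faster than with the internal ring alkene flanked by the quaternary carbon, which turns the allyl group into the C6–C7–C8 chain.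

Step 9
Reactants: 13 3-[(1S,5R,6R)-5-(tert-butyldimethylsilyloxy)-1,6-dimethylcyclohex-2-en-1-yl]propan-1-ol
Product: 15 3-[(1S,5R,6R)-5-(tert-butyldimethylsilyloxy)-1,6-dimethylcyclohex-2-en-1-yl]propanoic acid, via aldehyde 14 (not isolated)
Conditions: TEMPO (cat.), PhI(OAc)2, MeCN/H2O, rt
Reagents that add atoms: water, O
Why: Oxoammonium-catalysed oxidation of a primary alcohol through the aldehyde hydrate to the acid, which tolerates the alkene and the silyl ether.

Step 10
Reactants: 15 3-[(1S,5R,6R)-5-(tert-butyldimethylsilyloxy)-1,6-dimethylcyclohex-2-en-1-yl]propanoic acid; 16 (S)-4-benzyloxazolidin-2-one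
Product: 18 (S)-4-benzyl-3-{3-[(1S,5R,6R)-5-(tert-butyldimethylsilyloxy)-1,6-dimethylcyclohex-2-en-1-yl]propanoyl}oxazolidin-2-one, via mixed pivalic anhydride 17 (not isolated)
Conditions: PivCl, Et3N, THF, −20 °C; then LiCl, 16, −20 °C → rt
Reagents that add atoms: pivaloyl chloride, CC(C)(C)C(=O)Cl (atoms in 17 only); (S)-4-benzyloxazolidin-2-one 16, O=C1N[C@@H](Cc2ccccc2)CO1
Why: N-acylation of the Evans auxiliary by a mixed pivalic anhydride, in which the bulky pivaloyl carbonyl steers attack to the substrate carbonyl.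

Step 11
Reactants: 18 (S)-4-benzyl-3-{3-[(1S,5R,6R)-5-(tert-butyldimethylsilyloxy)-1,6-dimethylcyclohex-2-en-1-yl]propanoyl}oxazolidin-2-one; 19 acetyl chloride
Product: 21 (S)-4-benzyl-3-[(R)-2-{[(1S,5R,6R)-5-(tert-butyldimethylsilyloxy)-1,6-dimethylcyclohex-2-en-1-yl]methyl}-3-oxobutanoyl]oxazolidin-2-one, via lithium Z-enolate 20 (not isolated)
Conditions: LDA, THF, −78 °C; then cannulated into AcCl, THF, −78 °C
Reagents that add atoms: acetyl chloride 19, CC(=O)Cl
Why: Evans asymmetric acylation: the chelated lithium Z-enolate 20 is shielded on one face by the benzyl group, acetyl chloride enters from the other face and sets C7 as R, and A(1,3) strain keeps the C7–H bond of the β-keto imide out of alignment with both carbonyls so that it does not epimerise.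

Step 12
Reactants: 21 (S)-4-benzyl-3-[(R)-2-{[(1S,5R,6R)-5-(tert-butyldimethylsilyloxy)-1,6-dimethylcyclohex-2-en-1-yl]methyl}-3-oxobutanoyl]oxazolidin-2-one
Product: 22 (S)-4-benzyl-3-[(R)-2-{[(1S,5R,6R)-5-(tert-butyldimethylsilyloxy)-1,6-dimethylcyclohex-2-en-1-yl]methyl}-3-methylbut-3-enoyl]oxazolidin-2-one
Conditions: Zn, CH2Br2, TiCl4 (pre-aged reagent), THF/CH2Cl2, 0 °C → rt
Reagents that add atoms: dibromomethane, BrCBr
Why: Takai–Lombardo methylenation: the non-basic gem-dimetallic reagent turns the methyl ketone into the isopropenyl group without enolising C7 and leaves imide, carbamate, silyl ether and alkene alone.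

Step 13
Reactants: 22 (S)-4-benzyl-3-[(R)-2-{[(1S,5R,6R)-5-(tert-butyldimethylsilyloxy)-1,6-dimethylcyclohex-2-en-1-yl]methyl}-3-methylbut-3-enoyl]oxazolidin-2-one
Product: 24 (R)-2-{[(1S,5R,6R)-5-(tert-butyldimethylsilyloxy)-1,6-dimethylcyclohex-2-en-1-yl]methyl}-3-methylbut-3-enoic acid, via peroxy acid 23 (not isolated)
Conditions: LiOH, H2O2, THF/H2O, 0 °C; Na2SO3; 1 M HCl to pH 3, 0 °C
Reagents that add atoms: lithium hydroperoxide (from LiOH and H2O2), [Li+].[O-]O
Why: Hydroperoxide cleavage of an N-acyl oxazolidinone: the small α-effect nucleophile attacks the exocyclic carbonyl at 0 °C, which is too mild to epimerise or conjugate C7, and sulfite reduces peracid 23 to the acid.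

Step 14
Reactants: 24 (R)-2-{[(1S,5R,6R)-5-(tert-butyldimethylsilyloxy)-1,6-dimethylcyclohex-2-en-1-yl]methyl}-3-methylbut-3-enoic acid; 25 (trimethylsilyl)diazomethane
Product: 27 (R)-1-diazo-3-{[(1S,5R,6R)-5-(tert-butyldimethylsilyloxy)-1,6-dimethylcyclohex-2-en-1-yl]methyl}-4-methylpent-4-en-2-one, via mixed carbonic anhydride 26 (not isolated)
Conditions: i-BuOCOCl, N-methylmorpholine, THF, −20 °C; then TMSCHN2, MeCN, 0 °C → rt
Reagents that add atoms: isobutyl chloroformate, CC(C)COC(=O)Cl (atoms in 26 only); (trimethylsilyl)diazomethane 25, C[Si](C)(C)C=[N+]=[N-]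
Why: Arndt–Eistert-type C-acylation of (trimethylsilyl)diazomethane by a mixed carbonic anhydride, with the silyl group passing to the carbonate leaving group, and with a weak base at low temperature that avoids ketene formation and so preserves C7.

Step 15
Reactants: 27 (R)-1-diazo-3-{[(1S,5R,6R)-5-(tert-butyldimethylsilyloxy)-1,6-dimethylcyclohex-2-en-1-yl]methyl}-4-methylpent-4-en-2-one
Product: 28 tricyclic cyclopropyl ketone, 1,9-cyclo-3α-(tert-butyldimethylsilyloxy)-10βH-eremophil-11-en-8-one (cyclopropane C1–C9–C10 on the α face of ring A; H1, H9 and H10 mutually cis; 4β,5β-dimethyl; 7β-isopropenyl)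
Conditions: Rh2(OAc)4 (1 mol %), CH2Cl2, rt, slow syringe-pump addition of 27, high dilution
Reagents that add atoms: none
Why: Rh2(OAc)4 expels N2 from 27, and the electrophilic rhodium keto-carbenoid hands C9 over to the C1=C10 π bond in one asynchronous but suprafacial step that makes C9–C10 and C1–C9 together. The closest known reaction type is the Rh- or Cu-catalysed intramolecular cyclopropanation of δ,ε-unsaturated α-diazoketones to bicyclo[4.1.0]heptan-2-ones. Ring B (C5–C6–C7–C8–C9–C10) closes as a six-membered ring by bonding of C9 to the proximal alkene carbon C10 (exo mode), and the three-membered ring C1–C9–C10 closes in the same event by [2+1] addition. C10 is controlled by C5, because the C6–C7–C8 strap hangs from the α bond of C5, so C9 reaches only the α face and H10 is left β, cis to the C5 methyl; C1 follows from the suprafacial addition (H1 cis to H10), and C9 from ring strain, since C8 must stay on the same side of the cyclopropane as C5 (H9 cis to H1 and H10). The step needs chemoselectivity for the ring alkene: attack on the β,γ-isopropenyl bond would have to pass through a four-membered ring (the entry to a vinylogous Wolff rearrangement), the quaternary C5 removes the C–H bond that five-ring insertion would use, and slow addition at room temperature in an aprotic solvent suppresses carbene dimerisation and ketene chemistry. The neutral conditions leave the base-sensitive C7 centre, the silyl ether and the isopropenyl group untouched.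

Step 16
Reactants: 28 tricyclic cyclopropyl ketone
Product: 30 9β-hydroxy-3α-(tert-butyldimethylsilyloxy)-10βH-eremophil-11-en-8-one, via lithium C8-C9 enolate 29 (not isolated)
Conditions: Li, NH3/THF, t-BuOH (1 equiv), −78 °C; isoprene; NH3 removed, THF; 2-(phenylsulfonyl)-3-phenyloxaziridine, −78 °C; aq NH4Cl
Reagents that add atoms: 2-(phenylsulfonyl)-3-phenyloxaziridine, O=S(=O)(c1ccccc1)N1OC1c1ccccc1
Why: Dissolving-metal opening of a conjugated cyclopropyl ketone followed by Davis enolate hydroxylation: the ketyl radical anion cleaves the cyclopropane bond that runs nearly parallel to the carbonyl p orbitals (C1–C9, not the ring B bond C9–C10), C1 is protonated by t-BuOH, the ketone is stored as the regiodefined enolate 29 so that C7 is never deprotonated, and the oxaziridine approaches C9 from the convex β face, away from the axial C4–C5 bond, to give the equatorial 9β-alcohol.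

Step 17
Reactants: 30 9β-hydroxy-3α-(tert-butyldimethylsilyloxy)-10βH-eremophil-11-en-8-one
Product: 31 3α,9β-dihydroxy-10βH-eremophil-11-en-8-one
Conditions: HF·pyridine, THF, 0 °C → rt
Reagents that add atoms: none
Why: Fluoride-driven cleavage of the secondary silyl ether under weakly acidic conditions, chosen over basic TBAF so that the α-ketol and the β,γ-unsaturated ketone neither epimerise nor conjugate.

Step 18
Reactants: 31 3α,9β-dihydroxy-10βH-eremophil-11-en-8-one; 32 angelic acid
Product: 35 3α,9β-bis(angeloyloxy)-10βH-eremophil-11-en-8-one (CNP0174755.1), via angelic trichlorobenzoic anhydride 33 (not isolated), via 3-monoangelate 34 (not isolated)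
Conditions: 32, 2,4,6-trichlorobenzoyl chloride, Et3N, toluene, rt; then 31, 80 °C, no DMAP
Reagents that add atoms: angelic acid 32, C/C=C(/C)C(=O)O; 2,4,6-trichlorobenzoyl chloride, O=C(Cl)c1c(Cl)cc(Cl)cc1Cl (atoms in 33 only)
Why: Yamaguchi-type mixed-anhydride esterification run without DMAP: both equatorial secondary alcohols are acylated by 33, and the absence of a nucleophilic catalyst prevents addition–elimination at the angelate double bond, so the Z geometry is kept.

Compound list
1 | 3-ethoxy-2-methylcyclohex-2-en-1-one | CCOC1=C(C)C(=O)CCC1 | starting material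
2 | rac-6-acetoxy-3-ethoxy-2-methylcyclohex-2-en-1-one | CCOC1=C(C)C(=O)C(OC(C)=O)CC1 | intermediate
3 | (R)-3-ethoxy-6-hydroxy-2-methylcyclohex-2-en-1-one | CCOC1=C(C)C(=O)[C@H](O)CC1 | intermediate
4 | (R)-6-(tert-butyldimethylsilyloxy)-3-ethoxy-2-methylcyclohex-2-en-1-one | CCOC1=C(C)C(=O)[C@H](O[Si](C)(C)C(C)(C)C)CC1 | intermediate
5 | (6R)-6-(tert-butyldimethylsilyloxy)-3-ethoxy-2-methylcyclohex-2-en-1-ol (carbinol epimers) | CCOC1=C(C)C(O)[C@H](O[Si](C)(C)C(C)(C)C)CC1 | intermediate
6 | (R)-4-(tert-butyldimethylsilyloxy)-2-methylcyclohex-2-en-1-one | O=C1CC[C@@H](O[Si](C)(C)C(C)(C)C)C=C1C | intermediate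
7 | allyl bromide | C=CCBr | starting material
8 | lithium (3R,4R)-4-(tert-butyldimethylsilyloxy)-2,3-dimethylcyclohex-1-en-1-olate (3α-OTBS, 4β-Me) | [Li+].CC1=C([O-])CC[C@@H](O[Si](C)(C)C(C)(C)C)[C@@H]1C | intermediate
9 | (2R,3R,4R)-2-allyl-4-(tert-butyldimethylsilyloxy)-2,3-dimethylcyclohexan-1-one (3α-OTBS, 4β-Me, 5β-Me, 5α-allyl) | C=CC[C@@]1(C)C(=O)CC[C@@H](O[Si](C)(C)C(C)(C)C)[C@@H]1C | intermediate
10 | (4R,5R,6R)-6-allyl-4-(tert-butyldimethylsilyloxy)-5,6-dimethylcyclohex-1-en-1-yl triflate | C=CC[C@@]1(C)C(OS(=O)(=O)C(F)(F)F)=CC[C@@H](O[Si](C)(C)C(C)(C)C)[C@@H]1C | intermediate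
11 | tert-butyl{[(1R,2R,3S)-3-allyl-2,3-dimethylcyclohex-4-en-1-yl]oxy}dimethylsilane | C=CC[C@@]1(C)C=CC[C@@H](O[Si](C)(C)C(C)(C)C)[C@@H]1C | intermediate
12 | B-alkyl-9-borabicyclo[3.3.1]nonane adduct of 11 (boron on C8) | B1(CCC[C@@]2(C)C=CC[C@@H](O[Si](C)(C)C(C)(C)C)[C@@H]2C)C2CCCC1CCC2 | intermediate
13 | 3-[(1S,5R,6R)-5-(tert-butyldimethylsilyloxy)-1,6-dimethylcyclohex-2-en-1-yl]propan-1-ol | OCCC[C@@]1(C)C=CC[C@@H](O[Si](C)(C)C(C)(C)C)[C@@H]1C | intermediate
14 | 3-[(1S,5R,6R)-5-(tert-butyldimethylsilyloxy)-1,6-dimethylcyclohex-2-en-1-yl]propanal | O=CCC[C@@]1(C)C=CC[C@@H](O[Si](C)(C)C(C)(C)C)[C@@H]1C | intermediate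
15 | 3-[(1S,5R,6R)-5-(tert-butyldimethylsilyloxy)-1,6-dimethylcyclohex-2-en-1-yl]propanoic acid | OC(=O)CC[C@@]1(C)C=CC[C@@H](O[Si](C)(C)C(C)(C)C)[C@@H]1C | intermediate
16 | (S)-4-benzyloxazolidin-2-one | O=C1N[C@@H](Cc2ccccc2)CO1 | starting material
17 | mixed anhydride of 15 and pivalic acid | CC(C)(C)C(=O)OC(=O)CC[C@@]1(C)C=CC[C@@H](O[Si](C)(C)C(C)(C)C)[C@@H]1C | intermediate
18 | (S)-4-benzyl-3-{3-[(1S,5R,6R)-5-(tert-butyldimethylsilyloxy)-1,6-dimethylcyclohex-2-en-1-yl]propanoyl}oxazolidin-2-one | O=C(CC[C@@]1(C)C=CC[C@@H](O[Si](C)(C)C(C)(C)C)[C@@H]1C)N1[C@@H](Cc2ccccc2)COC1=O | intermediate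
19 | acetyl chloride | CC(=O)Cl | starting material
20 | lithium Z-enolate of imide 18 (O and C6 cis) | [Li+].[O-]/C(=C\C[C@@]1(C)C=CC[C@@H](O[Si](C)(C)C(C)(C)C)[C@@H]1C)N1[C@@H](Cc2ccccc2)COC1=O | intermediate
21 | β-keto imide, (7R)-acetyl derivative of 18 | CC(=O)[C@@H](C[C@@]1(C)C=CC[C@@H](O[Si](C)(C)C(C)(C)C)[C@@H]1C)C(=O)N1[C@@H](Cc2ccccc2)COC1=O | intermediate
22 | (7R)-isopropenyl imide | C=C(C)[C@@H](C[C@@]1(C)C=CC[C@@H](O[Si](C)(C)C(C)(C)C)[C@@H]1C)C(=O)N1[C@@H](Cc2ccccc2)COC1=O | intermediate
23 | peroxy acid corresponding to 24 | C=C(C)[C@@H](C[C@@]1(C)C=CC[C@@H](O[Si](C)(C)C(C)(C)C)[C@@H]1C)C(=O)OO | intermediate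
24 | (R)-2-{[(1S,5R,6R)-5-(tert-butyldimethylsilyloxy)-1,6-dimethylcyclohex-2-en-1-yl]methyl}-3-methylbut-3-enoic acid | C=C(C)[C@@H](C[C@@]1(C)C=CC[C@@H](O[Si](C)(C)C(C)(C)C)[C@@H]1C)C(=O)O | intermediate
25 | (trimethylsilyl)diazomethane | C[Si](C)(C)C=[N+]=[N-] | starting material
26 | isobutyl carbonic anhydride of 24 | C=C(C)[C@@H](C[C@@]1(C)C=CC[C@@H](O[Si](C)(C)C(C)(C)C)[C@@H]1C)C(=O)OC(=O)OCC(C)C | intermediate
27 | diazoketone, ring A cyclohexene with the (7R)-2-isopropenyl-4-diazo-3-oxobutyl chain on C5 | C=C(C)[C@@H](C[C@@]1(C)C=CC[C@@H](O[Si](C)(C)C(C)(C)C)[C@@H]1C)C(=O)C=[N+]=[N-] | intermediate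
28 | tricyclic cyclopropyl ketone (C1–C9–C10 three-membered ring on the α face of ring A) | C=C(C)[C@H]1C[C@@]2(C)[C@@H]3[C@H](C[C@@H](O[Si](C)(C)C(C)(C)C)[C@@H]2C)[C@@H]3C1=O | intermediate
29 | lithium C8–C9 enolate of the cis-decalone | [Li+].C=C(C)[C@H]1C[C@@]2(C)[C@H](CC[C@@H](O[Si](C)(C)C(C)(C)C)[C@@H]2C)C=C1[O-] | intermediate
30 | 9β-hydroxy-3α-(tert-butyldimethylsilyloxy)-10βH-eremophil-11-en-8-one | C=C(C)[C@H]1C[C@@]2(C)[C@H](CC[C@@H](O[Si](C)(C)C(C)(C)C)[C@@H]2C)[C@@H](O)C1=O | intermediate
31 | 3α,9β-dihydroxy-10βH-eremophil-11-en-8-one | C=C(C)[C@H]1C[C@@]2(C)[C@H](CC[C@@H](O)[C@@H]2C)[C@@H](O)C1=O | intermediate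
32 | angelic acid, (Z)-2-methylbut-2-enoic acid | C/C=C(/C)C(=O)O | starting material
33 | angelic 2,4,6-trichlorobenzoic anhydride | C/C=C(/C)C(=O)OC(=O)c1c(Cl)cc(Cl)cc1Cl | intermediate
34 | 3α-angeloyloxy-9β-hydroxy-10βH-eremophil-11-en-8-one | C=C(C)[C@H]1C[C@@]2(C)[C@H](CC[C@@H](OC(=O)/C(C)=C\C)[C@@H]2C)[C@@H](O)C1=O | intermediate
35 | 3α,9β-bis(angeloyloxy)-10βH-eremophil-11-en-8-one, CNP0174755.1 | C=C(C)[C@H]1C[C@@]2(C)[C@H](CC[C@@H](OC(=O)/C(C)=C\C)[C@@H]2C)[C@@H](OC(=O)/C(C)=C\C)C1=O | target

Total step count: 18. Longest linear sequence: 18 (fully linear from 1).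

Steps most likely to fail

Step 15. The carbenoid may be intercepted by the nearby isopropenyl π bond and drift into ketene-type rearrangement. It may dimerise, or it may add only sluggishly to an alkene that is flanked by a quaternary carbon. The fallback sets out from 27 and returns at 28, and it replaces the carbenoid by a radical–polar sequence that makes the same two bonds one after the other. Aqueous HBr in ether converts 27 into the bromomethyl ketone F1. A visible-light photoredox bromine-atom-transfer cyclisation then lets the C9 radical add 6-exo to C10 on the face of the tether; four-ring attack on the isopropenyl group is not a viable radical path. The C1 radical picks up bromine on the open β face and gives the cis-fused 1β-bromo decalone F2. Kinetic deprotonation at the less hindered C9 (KHMDS, THF, −78 °C) displaces bromide in a 3-exo-tet closure and forms the C1–C9 bond of 28.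

Step 12. The organometallic reagent may enolise the β-keto imide, with erosion of the C7 configuration, or it may attack the imide carbonyl. The fallback sets out from 21 and returns at 22, and it uses a two-stage Peterson olefination in place of a titanium carbenoid. The weakly basic organocerium reagent from TMSCH2MgCl and CeCl3 (THF, −78 °C) adds to the acetyl carbonyl and gives the isolable β-hydroxysilane F3. BF3·OEt2 in CH2Cl2 at low temperature then triggers anti elimination of silicon and oxygen. For structural reasons this elimination can place the double bond only at the terminal position, which gives 22.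

Step 16. Three things may go wrong here. Proton exchange while the ammonia is removed may let the enolate drift toward C7. Residual amide base may consume the oxidant. Facial discrimination in the oxygen transfer may be poor. The fallback sets out from 28 and returns at 30, and it separates reduction from oxidation. The Li/NH3 opening is run as before, but enolate 29 is silylated (TMSCl/Et3N, THF, after removal of ammonia) to the isolable trimethylsilyl enol ether F4, which can be purified and checked for regiochemistry. A Rubottom oxidation with dimethyldioxirane (acetone, −40 °C) attacks the electron-rich enol ether faster than the isopropenyl group, from the convex β face, and gives the 9β-trimethylsilyloxy ketone F5. Citric acid in methanol removes the trimethylsilyl group selectively and gives 30.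

Further compounds
F1 | step 15 | bromomethyl ketone, (R)-1-bromo-3-{[(1S,5R,6R)-5-(tert-butyldimethylsilyloxy)-1,6-dimethylcyclohex-2-en-1-yl]methyl}-4-methylpent-4-en-2-one | C=C(C)[C@@H](C[C@@]1(C)C=CC[C@@H](O[Si](C)(C)C(C)(C)C)[C@@H]1C)C(=O)CBr
F2 | step 15 | 1β-bromo-3α-(tert-butyldimethylsilyloxy)-10βH-eremophil-11-en-8-one | C=C(C)[C@H]1C[C@@]2(C)[C@H]([C@H](Br)C[C@@H](O[Si](C)(C)C(C)(C)C)[C@@H]2C)CC1=O
F3 | step 12 | β-hydroxysilane, (7R)-[2-hydroxy-1-(trimethylsilyl)propan-2-yl] imide (C11 epimers) | C[Si](C)(C)CC(C)(O)[C@@H](C[C@@]1(C)C=CC[C@@H](O[Si](C)(C)C(C)(C)C)[C@@H]1C)C(=O)N1[C@@H](Cc2ccccc2)COC1=O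
F4 | step 16 | C8–C9 trimethylsilyl enol ether of the cis-decalone | C=C(C)[C@H]1C[C@@]2(C)[C@H](CC[C@@H](O[Si](C)(C)C(C)(C)C)[C@@H]2C)C=C1O[Si](C)(C)C
F5 | step 16 | 9β-trimethylsilyloxy-3α-(tert-butyldimethylsilyloxy)-10βH-eremophil-11-en-8-one | C=C(C)[C@H]1C[C@@]2(C)[C@H](CC[C@@H](O[Si](C)(C)C(C)(C)C)[C@@H]2C)[C@@H](O[Si](C)(C)C)C1=O
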